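**Retrosynthetic overview**
1. 20 ⇐ 19 by removal of two acetates. Ring C (pyranone) is closed last from deoxybenzoin 18 plus one carbon of DMF; ring A is bought as phloroglucinol 17 and joined by C-acylation with arylacetic acid 16.
2. 16 ⇐ oxidative cleavage of the allyl group of 14. That aryl–CH2 bond (later the link between ring C and ring B) ⇐ para-Claisen rearrangement (two [3,3] shifts) of allyl aryl ether 8, which also frees the phenol oxygen for ring D.
3. Ring D ⇐ acid cyclodehydration of phenol–diol 11: the phenol oxygen attacks the tertiary carbinol carbon and the C3–O bond is untouched.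
4. Side chain and stereocentre ⇐ aryl Grignard from bromide 3 opening methyl (S)-glycidate 4 at CH2, then two MeMgBr additions to the ester.
5. Ring order: B (bought in 1) → D → A attached → C.

Assumption: methyl (2S)-glycidate 4 is taken as a commercial serine-derived building block; it supplies the single (S) stereocentre, which is carried through with retention.

**Step 1**
Reactants: 1 2-bromo-6-methoxyphenol; 2 allyl bromide
Product: 3 2-(allyloxy)-1-bromo-3-methoxybenzene
Conditions: K2CO3, acetone, reflux
Reagents that add atoms: none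
Why: Williamson ether synthesis, the phenoxide displacing bromide from the allylic halide by SN2; no stereocentre is involved.

**Step 2**
Reactants: 3 2-(allyloxy)-1-bromo-3-methoxybenzene; 4 methyl (2S)-oxirane-2-carboxylate
Product: 8 (2S)-1-[2-(allyloxy)-3-methoxyphenyl]-3-methylbutane-2,3-diol, via aryllithium 5 (not isolated), via arylmagnesium bromide 6 (not isolated), via hydroxy ester 7 (not isolated)
Conditions: n-BuLi, THF, −78 °C; MgBr2·OEt2; CuI (10 mol %), 4, −40 °C; then MeMgBr (3.5 equiv), −40 °C to rt; aq NH4Cl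
Reagents that add atoms: methylmagnesium bromide, C[Mg]Br
Why: Bromine–lithium exchange and transmetalation give an aryl Grignard reagent whose CuI-catalysed SN2 epoxide opening takes place at the unhindered CH2 of the glycidic ester, so the bought (S) carbinol carbon is never touched, and double Grignard addition of MeMgBr to the ester in the same flask builds the tertiary carbinol.

**Step 3**
Reactants: 8 (2S)-1-[2-(allyloxy)-3-methoxyphenyl]-3-methylbutane-2,3-diol
Product: 11 4-allyl-2-[(2S)-2,3-dihydroxy-3-methylbutyl]-6-methoxyphenol, via ortho-dienone 9 (not isolated), via para-dienone 10 (not isolated)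
Conditions: PhNEt2, 200 °C, sealed tube, argon
Reagents that add atoms: none
Why: Para-Claisen rearrangement: both ortho positions are blocked, so the [3,3] Claisen shift to an ortho-dienone is followed by a [3,3] Cope shift to the para-dienone and enolisation, which forms the aryl–CH2 bond and frees the phenol while the stereocentre is a spectator.

**Step 4**
Reactants: 11 4-allyl-2-[(2S)-2,3-dihydroxy-3-methylbutyl]-6-methoxyphenol
Product: 12 (3S)-6-allyl-8-methoxy-2,2-dimethylchroman-3-ol
Conditions: p-TsOH·H2O (10 mol %), toluene, 80 °C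
Reagents that add atoms: none
Why: Acid-catalysed cyclodehydration (SN1): only the tertiary carbinol can ionise and the phenol oxygen captures the cation in a six-membered closure, so ring D forms with one regiochemistry and the C3–O bond, hence the (S) configuration, is retained.

**Step 5**
Reactants: 12 (3S)-6-allyl-8-methoxy-2,2-dimethylchroman-3-ol
Product: 14 (3S)-6-allyl-2,2-dimethylchroman-3,8-diyl diacetate, via chromandiol 13 (not isolated)
Conditions: NaSEt, DMF, 110 °C; then 0 °C, Ac2O, pyridine, DMAP, rt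
Reagents that add atoms: acetic anhydride, CC(=O)OC(C)=O
Why: SN2 O-demethylation by ethanethiolate at the methyl carbon (no Lewis acid, so the tertiary ether of ring D is safe), followed by DMAP-catalysed acetylation of both hydroxyls in the same flask.

**Step 6**
Reactants: 14 (3S)-6-allyl-2,2-dimethylchroman-3,8-diyl diacetate
Product: 16 2-[(3S)-3,8-diacetoxy-2,2-dimethylchroman-6-yl]acetic acid, via arylacetaldehyde 15 (not isolated)
Conditions: O3, MeCN/H2O 9:1, 0 °C; N2 purge; then NaClO2, 0 °C to rt
Reagents that add atoms: ozone, O=[O+][O-]; sodium chlorite, [Na+].[O-]Cl=O; water, O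
Why: Ozonolysis in aqueous acetonitrile gives the aldehyde directly because water traps the carbonyl oxide, and Pinnick-type chlorite oxidation in the same pot gives the acid with the H2O2 formed acting as hypochlorite scavenger.

**Step 7**
Reactants: 16 2-[(3S)-3,8-diacetoxy-2,2-dimethylchroman-6-yl]acetic acid; 17 phloroglucinol
Product: 19 (3S)-6-(5,7-dihydroxy-4-oxo-4H-chromen-3-yl)-2,2-dimethylchroman-3,8-diyl diacetate, via deoxybenzoin 18 (not isolated)
Conditions: BF3·OEt2, 80 °C; then DMF, MsCl, 60 °C; aq NaOAc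
Reagents that add atoms: N,N-dimethylformamide, CN(C)C=O
Why: Friedel–Crafts C-acylation of phloroglucinol by the BF3-activated acid gives the deoxybenzoin, whose methylene is formylated by the Vilsmeier-type reagent from DMF and MsCl and then closes onto an ortho hydroxyl with loss of dimethylamine to form ring C.

**Step 8**
Reactants: 19 (3S)-6-(5,7-dihydroxy-4-oxo-4H-chromen-3-yl)-2,2-dimethylchroman-3,8-diyl diacetate
Product: 20 3-[(3S)-3,8-dihydroxy-2,2-dimethylchroman-6-yl]-5,7-dihydroxy-4H-chromen-4-one
Conditions: K2CO3, MeOH, rt, argon; then dilute HCl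
Reagents that add atoms: none
Why: Base-catalysed transesterification (Zemplén-type methanolysis) removes both acetates without breaking any bond to the stereocentre.

**Compound list**
1 | 2-bromo-6-methoxyphenol | COc1cccc(Br)c1O | starting material
2 | allyl bromide | C=CCBr | starting material
3 | 2-(allyloxy)-1-bromo-3-methoxybenzene | COc1cccc(Br)c1OCC=C | intermediate
4 | methyl (2S)-oxirane-2-carboxylate (methyl (S)-glycidate) | COC(=O)[C@@H]1CO1 | starting material
5 | [2-(allyloxy)-3-methoxyphenyl]lithium | [Li]c1cccc(OC)c1OCC=C | intermediate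
6 | [2-(allyloxy)-3-methoxyphenyl]magnesium bromide | Br[Mg]c1cccc(OC)c1OCC=C | intermediate
7 | methyl (2S)-3-[2-(allyloxy)-3-methoxyphenyl]-2-hydroxypropanoate (present as its magnesium alkoxide) | COC(=O)[C@@H](O)Cc1cccc(OC)c1OCC=C | intermediate
8 | (2S)-1-[2-(allyloxy)-3-methoxyphenyl]-3-methylbutane-2,3-diol | CC(C)(O)[C@@H](O)Cc1cccc(OC)c1OCC=C | intermediate
9 | 6-allyl-2-[(2S)-2,3-dihydroxy-3-methylbutyl]-6-methoxycyclohexa-2,4-dien-1-one (the regioisomeric ortho-dienone leads to the same 10) | CC(C)(O)[C@@H](O)CC1=CC=CC(CC=C)(OC)C1=O | intermediate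
10 | 4-allyl-2-[(2S)-2,3-dihydroxy-3-methylbutyl]-6-methoxycyclohexa-2,5-dien-1-one | CC(C)(O)[C@@H](O)CC1=CC(CC=C)C=C(OC)C1=O | intermediate
11 | 4-allyl-2-[(2S)-2,3-dihydroxy-3-methylbutyl]-6-methoxyphenol | CC(C)(O)[C@@H](O)Cc1cc(CC=C)cc(OC)c1O | intermediate
12 | (3S)-6-allyl-8-methoxy-2,2-dimethylchroman-3-ol | CC1(C)Oc2c(OC)cc(CC=C)cc2C[C@@H]1O | intermediate
13 | (3S)-6-allyl-2,2-dimethylchroman-3,8-diol (present as its sodium salt) | CC1(C)Oc2c(O)cc(CC=C)cc2C[C@@H]1O | intermediate
14 | (3S)-6-allyl-2,2-dimethylchroman-3,8-diyl diacetate | CC1(C)Oc2c(OC(C)=O)cc(CC=C)cc2C[C@@H]1OC(C)=O | intermediate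
15 | (3S)-2,2-dimethyl-6-(2-oxoethyl)chroman-3,8-diyl diacetate | CC1(C)Oc2c(OC(C)=O)cc(CC=O)cc2C[C@@H]1OC(C)=O | intermediate
16 | 2-[(3S)-3,8-diacetoxy-2,2-dimethylchroman-6-yl]acetic acid | CC1(C)Oc2c(OC(C)=O)cc(CC(=O)O)cc2C[C@@H]1OC(C)=O | intermediate
17 | phloroglucinol (benzene-1,3,5-triol) | Oc1cc(O)cc(O)c1 | starting material
18 | (3S)-2,2-dimethyl-6-[2-oxo-2-(2,4,6-trihydroxyphenyl)ethyl]chroman-3,8-diyl diacetate | CC1(C)Oc2c(OC(C)=O)cc(CC(=O)c3c(O)cc(O)cc3O)cc2C[C@@H]1OC(C)=O | intermediate
19 | (3S)-6-(5,7-dihydroxy-4-oxo-4H-chromen-3-yl)-2,2-dimethylchroman-3,8-diyl diacetate | CC1(C)Oc2c(OC(C)=O)cc(-c3coc4cc(O)cc(O)c4c3=O)cc2C[C@@H]1OC(C)=O | intermediate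
20 | 3-[(3S)-3,8-dihydroxy-2,2-dimethylchroman-6-yl]-5,7-dihydroxy-4H-chromen-4-one | CC1(C)Oc2c(O)cc(-c3coc4cc(O)cc(O)c4c3=O)cc2C[C@@H]1O | target

**Step count**
Total steps: 8. Longest linear sequence: 8 (from 1; compounds 2, 4 and 17 are bought and enter directly).

**Steps most likely to fail, with fallbacks**

Step 7 (hot BF3·OEt2 may open ring D or transfer the aryl acetate to phloroglucinol; any 8-O-deacetylated product still converges on 20 in step 8). The fallback replaces the Friedel–Crafts acylation by a Hoesch reaction of a nitrile at 0 °C. It sets out from aldehyde 15, isolated by stopping step 6 before the chlorite is added. NH2OH·HCl and NaOAc in EtOH give (3S)-6-[2-(hydroxyimino)ethyl]-2,2-dimethylchroman-3,8-diyl diacetate F7. Ac2O at 100 °C dehydrates it to (3S)-6-(cyanomethyl)-2,2-dimethylchroman-3,8-diyl diacetate F8, and re-acetylates any phenol freed by hydroxylamine. Phloroglucinol 17 with ZnCl2 and dry HCl in Et2O at 0 °C gives (3S)-6-[2-iminio-2-(2,4,6-trihydroxyphenyl)ethyl]-2,2-dimethylchroman-3,8-diyl diacetate chloride F9. Warm water hydrolyses F9 to deoxybenzoin 18, now isolated, and Me2NCH(OMe)2 in THF at 60 °C closes ring C; the route is rejoined at 19.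

Step 4 (a pinacol-type hydride shift of the β-hydroxy cation to the isopropyl ketone may compete with ring closure). The fallback acetylates the secondary hydroxyl before the rearrangement, so that ring D closes through an acetate-bridged 1,3-dioxolan-2-ylium ion that cannot undergo the hydride shift. It sets out from 8. Ac2O, pyridine and DMAP at 0 °C (the tertiary carbinol does not react) give (2S)-1-[2-(allyloxy)-3-methoxyphenyl]-3-hydroxy-3-methylbutan-2-yl acetate F4. The para-Claisen rearrangement under the conditions of step 3 gives (2S)-1-(5-allyl-2-hydroxy-3-methoxyphenyl)-3-hydroxy-3-methylbutan-2-yl acetate F5. BF3·OEt2 in CH2Cl2 at −20 °C ionises the tertiary carbinol, and capture by the phenol oxygen at the tertiary carbon gives (3S)-6-allyl-8-methoxy-2,2-dimethylchroman-3-yl acetate F6, again without breaking the C3–O bond. F6 is put through step 5 as it stands: the thiolate cleaves the methyl ether and the acetate alike to give 13 in the flask, and the route is rejoined at 14.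

Step 2 (the aryl Grignard may attack the ester, or methyl addition may be incomplete in the one-pot sequence). The fallback builds the tertiary carbinol before the epoxide is opened. It sets out from 4. MeLi (2.1 equiv) in Et2O at −78 °C adds twice to the ester and leaves the epoxide alone at this temperature, giving the lithium alkoxide of 2-[(2S)-oxiran-2-yl]propan-2-ol F1. This is silylated in the flask with Me3SiCl to trimethyl({2-[(2S)-oxiran-2-yl]propan-2-yl}oxy)silane F2, which also blocks Payne migration of the epoxide. The Grignard reagent 6, made from 3 as in step 2, opens the ester-free epoxide at CH2 under CuI catalysis to (2S)-1-[2-(allyloxy)-3-methoxyphenyl]-3-methyl-3-[(trimethylsilyl)oxy]butan-2-ol F3. Dilute aqueous citric acid removes the silyl group and the route is rejoined at 8.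

**Further compounds**
F1 | step 2 | 2-[(2S)-oxiran-2-yl]propan-2-ol (as lithium alkoxide) | CC(C)(O)[C@@H]1CO1
F2 | step 2 | trimethyl({2-[(2S)-oxiran-2-yl]propan-2-yl}oxy)silane | CC(C)(O[Si](C)(C)C)[C@@H]1CO1
F3 | step 2 | (2S)-1-[2-(allyloxy)-3-methoxyphenyl]-3-methyl-3-[(trimethylsilyl)oxy]butan-2-ol | CC(C)(O[Si](C)(C)C)[C@@H](O)Cc1cccc(OC)c1OCC=C
F4 | step 4 | (2S)-1-[2-(allyloxy)-3-methoxyphenyl]-3-hydroxy-3-methylbutan-2-yl acetate | CC(C)(O)[C@@H](OC(C)=O)Cc1cccc(OC)c1OCC=C
F5 | step 4 | (2S)-1-(5-allyl-2-hydroxy-3-methoxyphenyl)-3-hydroxy-3-methylbutan-2-yl acetate | CC(C)(O)[C@@H](OC(C)=O)Cc1cc(CC=C)cc(OC)c1O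
F6 | step 4 | (3S)-6-allyl-8-methoxy-2,2-dimethylchroman-3-yl acetate | CC1(C)Oc2c(OC)cc(CC=C)cc2C[C@@H]1OC(C)=O
F7 | step 7 | (3S)-6-[2-(hydroxyimino)ethyl]-2,2-dimethylchroman-3,8-diyl diacetate | CC1(C)Oc2c(OC(C)=O)cc(CC=NO)cc2C[C@@H]1OC(C)=O
F8 | step 7 | (3S)-6-(cyanomethyl)-2,2-dimethylchroman-3,8-diyl diacetate | CC1(C)Oc2c(OC(C)=O)cc(CC#N)cc2C[C@@H]1OC(C)=O
F9 | step 7 | (3S)-6-[2-iminio-2-(2,4,6-trihydroxyphenyl)ethyl]-2,2-dimethylchroman-3,8-diyl diacetate chloride | CC1(C)Oc2c(OC(C)=O)cc(CC(=[NH2+])c3c(O)cc(O)cc3O)cc2C[C@@H]1OC(C)=O.[Cl-]
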